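**Plan**
- Retrosynthesis: each C4=O is first retraced to C4=CH2 (carbonyl surrogate). Then both ring-C bonds C4–C4a are cut (to aryl iodide plus vinyl group), then both aryl ether bonds O1–C2, and last the C6–C6'' biaryl bond.
- Forward: the two A rings are joined first (directed lithiation and oxidative homocoupling of a resorcinol bis-MOM ether, para oxygen by C–H borylation/oxidation). Both B-ring chains are then attached to the 4,4'-diol, both C rings are closed in one operation, the ketones are unmasked and all protecting groups removed.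
- Enabling feature: in each ring A the ether carbon C8a lies para to the biaryl carbon C6, so the two carbons ortho to O1 (future C4a and C8) are equivalent and doubly oxygen-flanked. Iodine on either one, followed by 6-exo attack on the internal vinyl carbon (future C4, reached through O1–C2–C3), can only give the 6,6''-linked bis-chroman.
- Helpers: iodine (lost in the ring closure) and the exocyclic CH2 on C4 (removed by Lemieux–Johnson cleavage); MOM and acetate groups leave in the last step.
- Stereochemistry: both C2 centres come from one catalyst-controlled (R)-selective allylboration and are inverted to (S) in the Mitsunobu etherification; no later step touches them. The biaryl axis is not controlled.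

Key step: step 6

Remark: the target carries no descriptor for the hindered C6–C6'' axis, so from the diiodide onwards each compound is taken as the mixture of rotamers about this axis, which differ in nothing else.
Remark: each two-fold step passes through a half-converted species of the same kind; only that of the key step is numbered, because it is the substrate of the second ring closure.

**Step 1**
Reactants: 1 1,3-bis(methoxymethoxy)benzene (2 equiv)
Product: 3 2,2',6,6'-tetrakis(methoxymethoxy)-1,1'-biphenyl, via aryllithium 2 (not isolated)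
Conditions: n-BuLi, THF, 0 °C; then anhydrous CuCl2, −78 °C to rt
Reagents that add atoms: none
Why: directed ortho-metalation by the two MOM groups lithiates only C2 between the acetal oxygens, and oxidative homocoupling of the aryl metal species with CuCl2 should join two units to the tetra-ortho-oxygenated biaryl that becomes the C6–C6'' bond.

**Step 2**
Reactants: 3 2,2',6,6'-tetrakis(methoxymethoxy)-1,1'-biphenyl
Product: 5 2,2',6,6'-tetrakis(methoxymethoxy)-1,1'-biphenyl-4,4'-diol, via bis(pinacolboronate) 4 (not isolated)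
Conditions: [Ir(OMe)(cod)]2 (2 mol %), 4,4'-di-tert-butyl-2,2'-bipyridine (4 mol %), B2pin2, THF, 80 °C; then aq. H2O2, NaOH, 0 °C
Reagents that add atoms: hydrogen peroxide, OO (the two phenolic oxygens); bis(pinacolato)diboron, CC1(C)OB(OC1(C)C)B1OC(C)(C)C(C)(C)O1 (boron of 4 only)
Why: sterically governed iridium-catalysed C–H borylation attacks only C4 and C4', the one C–H per ring without an ortho substituent, and oxidation of each C–B bond should give the phenols that become O1.

**Step 3**
Reactants: 6 4-formylphenyl acetate (4-acetoxybenzaldehyde)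
Product: 8 4-[(1R)-1-hydroxybut-3-en-1-yl]phenyl acetate, via borate ester 7 (not isolated)
Conditions: allylB(pin), (R)-TRIP [(R)-3,3'-bis(2,4,6-triisopropylphenyl)-1,1'-binaphthyl-2,2'-diyl hydrogen phosphate] (5 mol %), toluene, −30 °C; aqueous work-up
Reagents that add atoms: allylboronic acid pinacol ester, C=CCB1OC(C)(C)C(C)(C)O1
Why: chiral phosphoric acid-catalysed allylboration through a chair six-membered transition state, in which (R)-TRIP hydrogen-bonds the boronate oxygen and the formyl hydrogen, should deliver allyl to the Re face and set the (R)-carbinol.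

**Step 4**
Reactants: 5 2,2',6,6'-tetrakis(methoxymethoxy)-1,1'-biphenyl-4,4'-diol; 8 4-[(1R)-1-hydroxybut-3-en-1-yl]phenyl acetate (2.4 equiv)
Product: 9 4,4'-bis{[(1S)-1-(4-acetoxyphenyl)but-3-en-1-yl]oxy}-2,2',6,6'-tetrakis(methoxymethoxy)-1,1'-biphenyl
Conditions: PPh3, DIAD, toluene, 0 °C to rt
Reagents that add atoms: none
Why: two-fold Mitsunobu etherification displaces each oxyphosphonium group by an unhindered 4-OH in an SN2 step with inversion, turning the (R)-carbinol into the (S)-aryl ether (future C2), while the acetoxy-substituted ring, being no donor, disfavours ionisation.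

**Step 5**
Reactants: 9 4,4'-bis{[(1S)-1-(4-acetoxyphenyl)but-3-en-1-yl]oxy}-2,2',6,6'-tetrakis(methoxymethoxy)-1,1'-biphenyl
Product: 10 4,4'-bis{[(1S)-1-(4-acetoxyphenyl)but-3-en-1-yl]oxy}-3,3'-diiodo-2,2',6,6'-tetrakis(methoxymethoxy)-1,1'-biphenyl
Conditions: NIS (2.05 equiv), MeCN, 0 °C to rt, dark
Reagents that add atoms: N-iodosuccinimide, O=C1CCC(=O)N1I
Why: electrophilic aromatic iodination should go to the tri-oxygen-activated ring A far faster than to the acetoxyphenyl ring or the alkene, the two open positions of each ring are equivalent, and the first iodine deactivates its ring against a second.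

**Step 6**
Reactants: 10 4,4'-bis{[(1S)-1-(4-acetoxyphenyl)but-3-en-1-yl]oxy}-3,3'-diiodo-2,2',6,6'-tetrakis(methoxymethoxy)-1,1'-biphenyl
Product: 12 (2S,2''S)-4',4'''-diacetoxy-5,5'',7,7''-tetrakis(methoxymethoxy)-4,4''-dimethylidene-6,6''-biflavan, via monocyclised iodide 11 (not isolated)
Conditions: Pd(OAc)2 (10 mol %), PPh3 (30 mol %), Ag2CO3 (2.2 equiv), MeCN, 80 °C
Reagents that add atoms: none
Why: Zerovalent palladium formed from Pd(OAc)2 and PPh3 inserts into each aryl C–I bond, the arylpalladium species adds syn across the tethered vinyl group so that the aryl carbon (future C4a) bonds to the internal alkene carbon (future C4), and β-hydride elimination of the only β-hydrogen (on C4) gives the exocyclic C4=CH2 alkene while Ag2CO3 takes up HI. The closest known reaction is the intramolecular Mizoroki–Heck cyclisation of 2-iodoaryl but-3-enyl ethers to 4-methylenechromans. Each ring C closes in the 6-exo-trig mode, the 7-endo mode being the disfavoured alternative. No stereocentre is formed: C2 takes no part and keeps its (S) configuration, and the biaryl axis is not controlled. The step needs exo closure and an alkene that stays exocyclic; the three-atom O1–C2–C3 tether secures the first and silver-assisted iodide abstraction (cationic palladium, fast release of the palladium hydride) the second. The 6,6'' connectivity needs no control because C8a is para to the biaryl bond, so the iodinated ortho carbon is C4a whichever one it is.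

**Step 7**
Reactants: 12 (2S,2''S)-4',4'''-diacetoxy-5,5'',7,7''-tetrakis(methoxymethoxy)-4,4''-dimethylidene-6,6''-biflavan
Product: 14 (2S,2''S)-4',4'''-diacetoxy-5,5'',7,7''-tetrakis(methoxymethoxy)-6,6''-biflavanone, via bis(diol) 13 (not isolated)
Conditions: OsO4 (5 mol %), NaIO4, 2,6-lutidine, 1,4-dioxane/H2O 3:1, rt
Reagents that add atoms: sodium periodate (NaIO4), [Na+].[O-]I(=O)(=O)=O (source of the ketone oxygens); OsO4, O=[Os](=O)(=O)=O (catalytic oxygen carrier)
Why: Lemieux–Johnson oxidation, in which OsO4 dihydroxylates each exocyclic 1,1-disubstituted alkene and NaIO4 cleaves the diol, should unmask both C4 ketones under lutidine-buffered conditions that do not epimerise C2.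

**Step 8**
Reactants: 14 (2S,2''S)-4',4'''-diacetoxy-5,5'',7,7''-tetrakis(methoxymethoxy)-6,6''-biflavanone
Product: 15 succedaneaflavanone
Conditions: 3 M aq. HCl/MeOH 1:5, 50 °C
Reagents that add atoms: none
Why: acid-catalysed acetal methanolysis should remove the four MOM groups and acid-catalysed transesterification the two aryl acetates, while the flavanone C2 centre is configurationally stable in acid (its racemisation is base-mediated).

**Compound list**
1 | 1,3-bis(methoxymethoxy)benzene | COCOc1cccc(OCOC)c1 | starting material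
2 | 2,6-bis(methoxymethoxy)phenyllithium | [Li]c1c(OCOC)cccc1OCOC | intermediate
3 | 2,2',6,6'-tetrakis(methoxymethoxy)-1,1'-biphenyl | COCOc1cccc(OCOC)c1-c1c(OCOC)cccc1OCOC | intermediate
4 | 4,4'-bis(4,4,5,5-tetramethyl-1,3,2-dioxaborolan-2-yl)-2,2',6,6'-tetrakis(methoxymethoxy)-1,1'-biphenyl | COCOc1cc(B2OC(C)(C)C(C)(C)O2)cc(OCOC)c1-c1c(OCOC)cc(B2OC(C)(C)C(C)(C)O2)cc1OCOC | intermediate
5 | 2,2',6,6'-tetrakis(methoxymethoxy)-1,1'-biphenyl-4,4'-diol | COCOc1cc(O)cc(OCOC)c1-c1c(OCOC)cc(O)cc1OCOC | intermediate
6 | 4-formylphenyl acetate | CC(=O)Oc1ccc(C=O)cc1 | starting material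
7 | 4-[(1R)-1-[(4,4,5,5-tetramethyl-1,3,2-dioxaborolan-2-yl)oxy]but-3-en-1-yl]phenyl acetate | C=CC[C@@H](OB1OC(C)(C)C(C)(C)O1)c1ccc(OC(C)=O)cc1 | intermediate
8 | 4-[(1R)-1-hydroxybut-3-en-1-yl]phenyl acetate | C=CC[C@@H](O)c1ccc(OC(C)=O)cc1 | intermediate
9 | 4,4'-bis{[(1S)-1-(4-acetoxyphenyl)but-3-en-1-yl]oxy}-2,2',6,6'-tetrakis(methoxymethoxy)-1,1'-biphenyl | C=CC[C@H](Oc1cc(OCOC)c(-c2c(OCOC)cc(O[C@@H](CC=C)c3ccc(OC(C)=O)cc3)cc2OCOC)c(OCOC)c1)c1ccc(OC(C)=O)cc1 | intermediate
10 | 3,3'-diiodo derivative of 9 (iodine ortho to each ether oxygen; axis not defined) | C=CC[C@H](Oc1cc(OCOC)c(-c2c(OCOC)cc(O[C@@H](CC=C)c3ccc(OC(C)=O)cc3)c(I)c2OCOC)c(OCOC)c1I)c1ccc(OC(C)=O)cc1 | intermediate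
11 | monocyclised iodide: one (2S)-4-methylideneflavan unit, the other ring A still bearing iodine and the (S)-homoallyl ether | C=C1C[C@@H](c2ccc(OC(C)=O)cc2)Oc2cc(OCOC)c(-c3c(OCOC)cc(O[C@@H](CC=C)c4ccc(OC(C)=O)cc4)c(I)c3OCOC)c(OCOC)c21 | intermediate
12 | (2S,2''S)-4',4'''-diacetoxy-5,5'',7,7''-tetrakis(methoxymethoxy)-4,4''-dimethylidene-6,6''-biflavan | C=C1C[C@@H](c2ccc(OC(C)=O)cc2)Oc2cc(OCOC)c(-c3c(OCOC)cc4c(c3OCOC)C(=C)C[C@@H](c3ccc(OC(C)=O)cc3)O4)c(OCOC)c21 | intermediate
13 | bis(diol) of 12: each C4 bears OH and CH2OH (C4 epimer mixture, erased on cleavage) | OCC1(O)C[C@@H](c2ccc(OC(C)=O)cc2)Oc2cc(OCOC)c(-c3c(OCOC)cc4c(c3OCOC)C(O)(CO)C[C@@H](c3ccc(OC(C)=O)cc3)O4)c(OCOC)c21 | intermediate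
14 | (2S,2''S)-4',4'''-diacetoxy-5,5'',7,7''-tetrakis(methoxymethoxy)-6,6''-biflavanone | O=C1C[C@@H](c2ccc(OC(C)=O)cc2)Oc2cc(OCOC)c(-c3c(OCOC)cc4c(c3OCOC)C(=O)C[C@@H](c3ccc(OC(C)=O)cc3)O4)c(OCOC)c21 | intermediate
15 | succedaneaflavanone, (2S,2''S)-4',4''',5,5'',7,7''-hexahydroxy-6,6''-biflavanone | O=C1C[C@@H](c2ccc(O)cc2)Oc2cc(O)c(-c3c(O)cc4c(c3O)C(=O)C[C@@H](c3ccc(O)cc3)O4)c(O)c21 | target

**Step count and risks**
Total: 8 steps. Longest linear sequence: 7 steps (1 to 15 through steps 1, 2, 4, 5, 6, 7, 8); step 3 is a one-step side branch.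

Steps most likely to fail:

Step 6. Palladium hydride may re-add and move the new double bond into the ring (a 4-methyl-2H-chromene cannot be cleaved to the ketone), closure may go 7-endo, or the crowded electron-rich aryl iodide may lose iodine reductively. The fallback closes the same bonds without metal at the acid oxidation level and sets out from 9, so step 5 is skipped. OsO4/NaIO4/2,6-lutidine cleaves both vinyl groups to the dialdehyde F1. Pinnick oxidation (NaClO2, NaH2PO4, 2-methyl-2-butene) gives the diacid F2. TFAA in CH2Cl2 at −20 to 0 °C forms the bis(acyl trifluoroacetate) F3, which should close both rings by intramolecular Friedel–Crafts acylation at the same equivalent ortho carbons. This gives 14 directly, where the route is rejoined before step 8; MOM loss in the acidic medium is the point to watch there.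

Step 5. NIS may attack the vinyl groups, or one ring may take up two iodine atoms. The fallback needs no halide and sets out from 5 and 6. Propargylation of 6 with allenylboronic acid pinacol ester under (R)-TRIP should give, through the borate ester F4, the (R)-homopropargyl alcohol F5. Mitsunobu reaction with 5 gives the bis(but-3-ynyl) ether F6. Gold-catalysed two-fold 6-exo-dig hydroarylation (Ph3PAuNTf2, CH2Cl2, rt) by the same ortho carbons should give 12, where the route is rejoined before step 7.

Step 1. The doubly ortho-substituted aryl metal species may take up chlorine from CuCl2 or be protonated instead of coupling. The fallback is a cross-coupling and sets out from 1. The aryllithium 2 is quenched with I2 to give the aryl iodide F7, and in a second batch with 2-isopropoxy-4,4,5,5-tetramethyl-1,3,2-dioxaborolane to give the pinacol boronate F8. Suzuki–Miyaura coupling of F7 and F8 (Pd(OAc)2, SPhos, K3PO4, toluene/H2O, 100 °C) should give 3, where the route is rejoined before step 2.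

**Further compounds**
F1 | step 6 | bis-aldehyde from 9, 4,4'-bis{[(1S)-1-(4-acetoxyphenyl)-3-oxopropyl]oxy}-2,2',6,6'-tetrakis(methoxymethoxy)-1,1'-biphenyl | O=CC[C@H](Oc1cc(OCOC)c(-c2c(OCOC)cc(O[C@@H](CC=O)c3ccc(OC(C)=O)cc3)cc2OCOC)c(OCOC)c1)c1ccc(OC(C)=O)cc1
F2 | step 6 | diacid, (3S,3'S)-3,3'-{[2,2',6,6'-tetrakis(methoxymethoxy)-1,1'-biphenyl-4,4'-diyl]bis(oxy)}bis[3-(4-acetoxyphenyl)propanoic acid] | OC(=O)C[C@H](Oc1cc(OCOC)c(-c2c(OCOC)cc(O[C@@H](CC(O)=O)c3ccc(OC(C)=O)cc3)cc2OCOC)c(OCOC)c1)c1ccc(OC(C)=O)cc1
F3 | step 6 | bis(acyl trifluoroacetate) of F2 | O=C(C[C@H](Oc1cc(OCOC)c(-c2c(OCOC)cc(O[C@@H](CC(=O)OC(=O)C(F)(F)F)c3ccc(OC(C)=O)cc3)cc2OCOC)c(OCOC)c1)c1ccc(OC(C)=O)cc1)OC(=O)C(F)(F)F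
F4 | step 5 | pinacol borate ester of F5 | C#CC[C@@H](OB1OC(C)(C)C(C)(C)O1)c1ccc(OC(C)=O)cc1
F5 | step 5 | 4-[(1R)-1-hydroxybut-3-yn-1-yl]phenyl acetate | C#CC[C@@H](O)c1ccc(OC(C)=O)cc1
F6 | step 5 | 4,4'-bis{[(1S)-1-(4-acetoxyphenyl)but-3-yn-1-yl]oxy}-2,2',6,6'-tetrakis(methoxymethoxy)-1,1'-biphenyl | C#CC[C@H](Oc1cc(OCOC)c(-c2c(OCOC)cc(O[C@@H](CC#C)c3ccc(OC(C)=O)cc3)cc2OCOC)c(OCOC)c1)c1ccc(OC(C)=O)cc1
F7 | step 1 | 2-iodo-1,3-bis(methoxymethoxy)benzene | COCOc1cccc(OCOC)c1I
F8 | step 1 | 2-[2,6-bis(methoxymethoxy)phenyl]-4,4,5,5-tetramethyl-1,3,2-dioxaborolane | COCOc1cccc(OCOC)c1B1OC(C)(C)C(C)(C)O1
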